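## The problem

Numbering: chromanone O1–C8a (ring A is C4a–C8a), ring B C1'–C6', dihydrofuran O1''/C2''/C3''.

The target 22 is a (2S)-5,7-dihydroxyflavanone whose ring B is also the benzo ring of a trans-2,3-diaryl-2,3-dihydrobenzofuran. O1'' sits on C4' and C3'' on C5'; C2'' carries a 4-hydroxyphenyl group, C3'' a 3,5-dihydroxyphenyl group, and C8 of ring A a (Z)-3-methylbuta-1,3-dienyl chain. Three sp3–aryl bonds at benzylic stereocentres have to be made (C2–C1', C3''–C5', C3''–resorcinol ring). C2''(R) and C3''(R) are adjacent and trans, the more stable arrangement, so one can set the other. C2(S) lies across ring B from them and needs reagent control. The fragile parts are: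

- the dienyl phenol, a valence isomer of a 2,2-dimethylchromene that re-closes or isomerises with heat or acid;
- flavanone C2, which epimerises through the chalcone under base;
- the C2''–O1'' benzylic ether, which ionises in acid because of the para oxygen;
- six oxidisable phenols.

The enabling feature is that O1''–C2''(aryl)–C3''–C5' maps onto O1–C2(aryl)–C3 and C4a of a 2-arylchroman-4-one built on ring B, in which C5' would carry the carbonyl carbon. A 1,2-shift of that ring carbon from C4 to C3 therefore contracts the pyranone to the dihydrofuran and makes the C5'–C3'' bond. The old carbonyl carbon remains as an ester on C3'', a handle for the resorcinol ring.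

## Retrosynthesis

**22 to 20.** The O7–C(Me)2 bond is re-formed on paper: the Z-dienyl phenol is the product of 6π ring opening and 1,7-hydrogen shift of pyranoflavanone 20. A cross-coupling of a Z-dienyl metal at C8 would need a regiodefined halide on a hexaphenol and a base. Chromene 20 is thermally robust, masks O7 and fixes the C8 regiochemistry. The forward step must be a photochemical opening that leaves C2 alone.

**20 to 19.** The five phenols are traced back to benzyl ethers. Benzyl survives every earlier step, including the acidic oxidative key step, and is removed by BCl3 at low temperature without hydrogenating the chromene.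

**19 to 13 and 18.** The C2–C1' bond is cut. A chalcone cyclisation would make the same ring with no control at C2; a catalytic asymmetric conjugate arylation of pyranochromone 18 by boronate 13 sets C2 by the ligand. The fragments are of similar size. The forward reaction must tolerate an ortho-alkoxy arylboron and an electron-rich chromone.

**18 to 17, 15 and 14.** The O7–C(Me)2 and C8–C bonds of the pyran are cut. A propargyl ether Claisen sequence on 5,7-dihydroxychromone 14 (through ether 15 to pyranochromone 17) places the ring at C8; benzylation of 17 gives 18.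

**13 to 12.** The C–B bond is cut back to a C–Cl bond. Chlorine is chosen because it survives rhodium, trivalent iodine and nickel/photoredox chemistry and is distinguished from the bromide used in the arylation step.

**12 to 10 and 11; 10 to 9.** The C3''–aryl bond is cut to acid 10 and bromide 11. A decarboxylative arylation uses the carboxyl that the key step leaves at C3''. The aryl group should enter anti to the C2'' aryl group. Acid 10 comes from ester 9 by saponification.

**9 to 7 (key disconnection).** The C3–C3a bond of the dihydrobenzofuran is cut and the ring carbon is returned to the ester carbon, giving (2R)-flavanone 7. Against a C–O or C2''–C3'' closure, this makes the quaternary-free trans ring from a compound with a single stereocentre. The forward step must migrate the ring carbon, not the C2 aryl group, and must not open the pyranone.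

**7 to 5 and 6.** The C2–aryl bond is cut to chromone 5 and boronic acid 6; the forward step is an asymmetric 1,4-addition that sets C2(R), the future C2''.

**5 to 3, 2 and 1.** The pyranone carbon comes from a formamide acetal; acetophenone 3 comes from 4-chlororesorcinol 1 by acylation (2) and benzylation.

## Roads not taken

**Alternative 1:** The cut is the C4a–C8a bond of ring A, grown last from triketo ester A1, which already carries the dihydrobenzofuran as a cinnamoyl end. Mg(OMe)2 would drive attack of chain carbon C6 on the ester carbon, and enolisation would give the phloroglucinol ring of chalcone A2, to be closed to the flavanone.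

- Merits: it mirrors the biosynthesis, ring A needs no protecting groups, and the C2–C1' connection is present from the start instead of being made late on hindered partners.
- Weak points: a 3,5,7-triketo ester can fold in several ways (aldol closure to a resorcylate, lactonisation to a hydroxypyranone), and the enone end of A1 is a Michael acceptor for its own enolates. The 2',6'-dihydroxychalcone A2 closes to the flavanone spontaneously, so C2 forms without control. The dienyl chain would then have to go onto C8 of a free phloroglucinol ring in competition with C6 and the resorcinol ring.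
- Comparison: Alternative 1 is better at the C2–C1' bond. The chosen plan pays with a demanding conjugate arylation (step 12) but gains catalyst control at C2 and fixed C8 regiochemistry. Alternative 1 also does not build the dihydrofuran, so it would need one of the other constructions as well.

**Alternative 2:** The cut is C2''–C3''. Diaryldiazomethane A3 with Rh2(R-PTAD)4 would give a donor/donor carbene that inserts into the benzylic ether C–H bond, closing the ring as cis compound A4 with C3'' as in the target; C2'' would be inverted later.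

- Merits: one catalytic asymmetric step closes the ring, sets both centres and has the C3'' aryl group already in place. That is shorter than ring contraction, saponification and decarboxylative arylation, and this advantage is real.
- Weak points: the product is cis, so C2'' must be inverted by acid-mediated opening and re-closure through the para-alkoxybenzyl cation, which MOM ethers tolerate poorly and which rests on a thermodynamic preference. Electron-rich diaryldiazomethanes are labile and must be made from the hydrazone and used at once.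
- Comparison: C3'' is under catalyst control in A4, which is more certain than the substrate-controlled radical coupling of the chosen plan. The chosen plan sets against this a trans ring obtained directly, no late stereochemical correction, no diazo handling and cheap reagents in the ring-forming step.

**Alternative 3:** The cut is O1''–C2''. Anodic (non-Kolbe) decarboxylation of triarylpropanoic acid A5 would give a para-alkoxybenzyl cation at C2'', trapped by the ortho phenol of ring B to give trans ester A6.

- Merits: the closure gives trans directly, C3'' is preset, no chemical oxidant is used (the chosen plan consumes PhI(OAc)2), and the ring B ester is a useful handle towards the flavanone.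
- Weak points: A5 holds a free phenol and three alkoxyarenes that are oxidised at or below the potential a carboxylate needs, so the anode would attack the arenes first. The cation has a neighbouring carbon with two aryl groups and a hydrogen, which invites a 1,2-aryl shift or proton loss to a triarylethene. Acid formed at the anode threatens the MOM groups. A5 itself needs an asymmetric multistep synthesis of its triarylmethine centre.
- Comparison: both plans give the trans ring in the ring-forming step, and Alternative 3 is cleaner in reagents. The chosen plan sets against that a close precedent for its key step and a precursor with one stereocentre made by a catalytic arylation.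

Key step: step 5

## Route

Assumption: the ligand antipodes named in steps 4 and 12 are those expected, by analogy with rhodium–biaryl-bisphosphine catalysts on cyclic enones, to give the configurations drawn; the sense would be confirmed by correlation on the first run and the antipode exchanged if needed. MeO-F12-BIPHEP is 2,2'-bis[bis(3,4,5-trifluorophenyl)phosphino]-6,6'-dimethoxybiphenyl; dtbbpy is 4,4'-di-tert-butyl-2,2'-bipyridine.

Step 1
Reactants: 1 4-chlororesorcinol
Product: 2 1-(5-chloro-2,4-dihydroxyphenyl)ethanone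
Conditions: AcOH, ZnCl2, 140 °C
Reagents that add atoms: acetic acid, CC(=O)O
Why: Nencki-type Friedel–Crafts acylation; the carbon para to one hydroxyl and ortho to the other is the only doubly activated, unhindered position, and chlorine blocks the alternative.

Step 2
Reactants: 2 1-(5-chloro-2,4-dihydroxyphenyl)ethanone
Product: 3 1-[4-(benzyloxy)-5-chloro-2-hydroxyphenyl]ethanone
Conditions: BnBr (1.05 equiv), K2CO3, acetone, 56 °C
Reagents that add atoms: benzyl bromide, BrCc1ccccc1
Why: Williamson etherification; the 2-hydroxyl is hydrogen-bonded to the ketone and stays free, so only the 4-hydroxyl reacts.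

Step 3
Reactants: 3 1-[4-(benzyloxy)-5-chloro-2-hydroxyphenyl]ethanone
Product: 5 7-(benzyloxy)-6-chloro-4H-chromen-4-one, via enaminone 4 (not isolated)
Conditions: Me2NCH(OMe)2, toluene, 100 °C; then HCl, CH2Cl2, 40 °C
Reagents that add atoms: N,N-dimethylformamide dimethyl acetal, COC(OC)N(C)C
Why: Enaminone condensation at the acetyl group followed by acid-promoted addition–elimination of the phenol, the standard chromone synthesis from 2-hydroxyacetophenones.

Step 4
Reactants: 5 7-(benzyloxy)-6-chloro-4H-chromen-4-one; 6 4-(benzyloxy)phenylboronic acid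
Product: 7 (2R)-7-(benzyloxy)-2-[4-(benzyloxy)phenyl]-6-chlorochroman-4-one
Conditions: [RhCl(C2H4)2]2 (cat.), (R)-MeO-F12-BIPHEP (cat.), KOH (cat.), toluene/H2O, 25 °C
Reagents that add atoms: none
Why: Hayashi–Miyaura asymmetric 1,4-addition to a chromone; the aryl–rhodium species adds across C2=C3 on the face chosen by the bisphosphine, which sets C2 (the future C2''), and the mild, nearly base-free medium avoids retro-oxa-Michael opening; the aryl chloride is inert to monovalent rhodium.

Step 5
Reactants: 7 (2R)-7-(benzyloxy)-2-[4-(benzyloxy)phenyl]-6-chlorochroman-4-one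
Product: 9 methyl (2R,3R)-6-(benzyloxy)-2-[4-(benzyloxy)phenyl]-5-chloro-2,3-dihydrobenzofuran-3-carboxylate, via enol ether 8 (not isolated)
Conditions: HC(OMe)3, H2SO4, 0 °C; then PhI(OAc)2 (1.2 equiv), 0 to 20 °C; aq. NaHCO3 work-up
Reagents that add atoms: trimethyl orthoformate, COC(OC)OC; water, O
Why: Acid and the orthoformate turn ketone 7 into enol ether 8, which trivalent iodine attacks at C3 on the face opposite the C2 aryl group, and methanol adds at C4 to give a 3-iodanyl 4,4-dimethoxyflavan. In its diequatorial half-chair the C3–I bond lies anti to the C4–C4a ring bond, so ring carbon C4a moves from C4 to C3 through a bridged phenonium transition state as iodobenzene leaves, and the dimethoxycarbenium ion left at C4 becomes the methyl ester on work-up. The closest known reaction type is the oxidative 1,2-aryl shift of aryl ketones and flavanones with PhI(OAc)2 or Tl(NO3)3 in trimethyl orthoformate, which gives methyl trans-2-aryl-2,3-dihydrobenzofuran-3-carboxylates. The five-membered ring is closed by ring contraction, a 1,2-shift with inversion at C3 and not a cyclisation onto a π bond, and the bond made is the future C5'–C3'' bond. The new stereocentre C3 is controlled by C2: both the migration geometry and equilibration at the epimerisable ester-bearing carbon place the ester trans to the C2 aryl group, while C2 takes no part and is retained. The step needs migration of the ring carbon in preference to a C2-to-C3 shift of the 4-benzyloxyphenyl group or dehydrogenation to the flavone; C4a is activated twice, by O1 ortho and the 7-benzyloxy group para, whereas the C2 aryl group has one donor and must become axial to migrate. The chlorine at C6 blocks the most nucleophilic ring position against iodination, and forming 8 before the oxidant is added keeps the time in strong acid short, which limits acid-promoted opening of the pyranone and loss of configuration at C2.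

Step 6
Reactants: 9 methyl (2R,3R)-6-(benzyloxy)-2-[4-(benzyloxy)phenyl]-5-chloro-2,3-dihydrobenzofuran-3-carboxylate
Product: 10 (2R,3R)-6-(benzyloxy)-2-[4-(benzyloxy)phenyl]-5-chloro-2,3-dihydrobenzofuran-3-carboxylic acid
Conditions: LiOH·H2O, THF/MeOH/H2O, 20 °C; then dilute HCl
Reagents that add atoms: lithium hydroxide, [Li+].[OH-]
Why: Ester saponification; any enolisation at C3 returns the more stable trans acid, and elimination of the ring oxygen from the enolate is slow because the C2–O bond lies in the nodal plane of the enolate (5-endo geometry).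

Step 7
Reactants: 10 (2R,3R)-6-(benzyloxy)-2-[4-(benzyloxy)phenyl]-5-chloro-2,3-dihydrobenzofuran-3-carboxylic acid; 11 1,3-bis(benzyloxy)-5-bromobenzene
Product: 12 (2R,3R)-6-(benzyloxy)-3-[3,5-bis(benzyloxy)phenyl]-2-[4-(benzyloxy)phenyl]-5-chloro-2,3-dihydrobenzofuran
Conditions: [Ir(dF(CF3)ppy)2(dtbbpy)]PF6 (cat.), NiCl2·dme (cat.), dtbbpy, Cs2CO3, DMF, blue LEDs, 25 °C
Reagents that add atoms: none
Why: Nickel/photoredox decarboxylative arylation of a secondary benzylic carboxylic acid; the planar C3 radical is captured by the aryl–nickel species on the face anti to the C2 aryl group, so reductive elimination should give the trans product, and the electron-rich aryl chloride is much slower than the bromide in oxidative addition.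

Step 8
Reactants: 12 (2R,3R)-6-(benzyloxy)-3-[3,5-bis(benzyloxy)phenyl]-2-[4-(benzyloxy)phenyl]-5-chloro-2,3-dihydrobenzofuran
Product: 13 2-{(2R,3R)-6-(benzyloxy)-3-[3,5-bis(benzyloxy)phenyl]-2-[4-(benzyloxy)phenyl]-2,3-dihydrobenzofuran-5-yl}-4,4,5,5-tetramethyl-1,3,2-dioxaborolane
Conditions: Pd2(dba)3 (cat.), XPhos, B2pin2, KOAc, 1,4-dioxane, 100 °C
Reagents that add atoms: bis(pinacolato)diboron, CC1(C)OB(OC1(C)C)B1OC(C)(C)C(C)(C)O1
Why: Miyaura borylation; the bulky electron-rich biarylphosphine lets zerovalent palladium insert into the hindered, electron-rich C–Cl bond, and acetate is too weak a base to trigger Suzuki homocoupling.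

Step 9
Reactants: 14 5,7-dihydroxy-4H-chromen-4-one
Product: 15 5-hydroxy-7-[(2-methylbut-3-yn-2-yl)oxy]-4H-chromen-4-one
Conditions: 3-chloro-3-methylbut-1-yne, K2CO3, KI, CuI (cat.), acetone, 56 °C
Reagents that add atoms: 3-chloro-3-methylbut-1-yne, CC(C)(Cl)C#C
Why: Copper-assisted O-alkylation of a phenol with a tertiary propargylic chloride; only the acidic 7-hydroxyl reacts because the 5-hydroxyl is chelated to the carbonyl.

Step 10
Reactants: 15 5-hydroxy-7-[(2-methylbut-3-yn-2-yl)oxy]-4H-chromen-4-one
Product: 17 5-hydroxy-8,8-dimethyl-4H,8H-pyrano[2,3-h]chromen-4-one, via allenylphenol 16 (not isolated)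
Conditions: PhNEt2, 190 °C
Reagents that add atoms: none
Why: Aryl propargyl ether Claisen rearrangement, tautomerisation to 16, 1,5-hydrogen shift and 6π electrocyclisation; C8 is expected to be attacked in preference to C6 because the C7–C8 bond of the chromone has more double-bond character and C6 is flanked by the chelated 5-hydroxyl.

Step 11
Reactants: 17 5-hydroxy-8,8-dimethyl-4H,8H-pyrano[2,3-h]chromen-4-one
Product: 18 5-(benzyloxy)-8,8-dimethyl-4H,8H-pyrano[2,3-h]chromen-4-one
Conditions: BnBr, K2CO3, DMF, 60 °C
Reagents that add atoms: benzyl bromide, BrCc1ccccc1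
Why: Williamson etherification of the chelated 5-hydroxyl under forcing but non-nucleophilic conditions that leave the chromone ring intact; masking it removes an acidic, chelating group from the rhodium step.

Step 12
Reactants: 13 2-{(2R,3R)-6-(benzyloxy)-3-[3,5-bis(benzyloxy)phenyl]-2-[4-(benzyloxy)phenyl]-2,3-dihydrobenzofuran-5-yl}-4,4,5,5-tetramethyl-1,3,2-dioxaborolane; 18 5-(benzyloxy)-8,8-dimethyl-4H,8H-pyrano[2,3-h]chromen-4-one
Product: 19 (2S)-5-(benzyloxy)-2-{(2R,3R)-6-(benzyloxy)-3-[3,5-bis(benzyloxy)phenyl]-2-[4-(benzyloxy)phenyl]-2,3-dihydrobenzofuran-5-yl}-8,8-dimethyl-2,3-dihydro-4H,8H-pyrano[2,3-h]chromen-4-one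
Conditions: [RhCl(C2H4)2]2 (cat.), (S)-MeO-F12-BIPHEP (cat.), K3PO4, 1,4-dioxane/H2O, 50 °C; 18 in excess
Reagents that add atoms: none
Why: Hayashi–Miyaura asymmetric 1,4-addition with the opposite ligand antipode to step 4; the existing stereocentres are meta and para to the boron-bearing carbon, so the catalyst alone should decide the face at C2 (S), and the unactivated chromene double bond does not compete with the enone.

Step 13
Reactants: 19 (2S)-5-(benzyloxy)-2-{(2R,3R)-6-(benzyloxy)-3-[3,5-bis(benzyloxy)phenyl]-2-[4-(benzyloxy)phenyl]-2,3-dihydrobenzofuran-5-yl}-8,8-dimethyl-2,3-dihydro-4H,8H-pyrano[2,3-h]chromen-4-one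
Product: 20 (2S)-2-[(2R,3R)-3-(3,5-dihydroxyphenyl)-6-hydroxy-2-(4-hydroxyphenyl)-2,3-dihydrobenzofuran-5-yl]-5-hydroxy-8,8-dimethyl-2,3-dihydro-4H,8H-pyrano[2,3-h]chromen-4-one
Conditions: BCl3, C6HMe5, CH2Cl2, −78 °C; then MeOH
Reagents that add atoms: none
Why: Lewis-acid cleavage of aryl benzyl ethers with pentamethylbenzene as a non-basic cation trap, which prevents C-benzylation of the electron-rich rings; the low temperature is chosen to spare the chromene double bond, the C2''–O bond and flavanone C2.

Step 14
Reactants: 20 (2S)-2-[(2R,3R)-3-(3,5-dihydroxyphenyl)-6-hydroxy-2-(4-hydroxyphenyl)-2,3-dihydrobenzofuran-5-yl]-5-hydroxy-8,8-dimethyl-2,3-dihydro-4H,8H-pyrano[2,3-h]chromen-4-one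
Product: 22 (2S)-2-[(2R,3R)-3-(3,5-dihydroxyphenyl)-6-hydroxy-2-(4-hydroxyphenyl)-2,3-dihydrobenzofuran-5-yl]-5,7-dihydroxy-8-[(1Z)-3-methylbuta-1,3-dien-1-yl]chroman-4-one, via quinone allide 21 (not isolated)
Conditions: hν (350 nm, Pyrex), degassed MeCN, high dilution, 10 °C; stopped at partial conversion, 20 recovered
Reagents that add atoms: none
Why: Known photochemistry of 2,2-dimethyl-2H-chromenes: 6π ring opening to the o-quinone allide 21, then a thermal 1,7-hydrogen shift from a methyl group to the carbonyl oxygen; the shift needs the cis, s-cis geometry inherited from the ring, which makes the new chain double bond Z, and no stereocentre is touched.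

## Compound list

1 | 4-chlororesorcinol | Oc1ccc(Cl)c(O)c1 | starting material
2 | 1-(5-chloro-2,4-dihydroxyphenyl)ethanone | CC(=O)c1cc(Cl)c(O)cc1O | intermediate
3 | 1-[4-(benzyloxy)-5-chloro-2-hydroxyphenyl]ethanone | CC(=O)c1cc(Cl)c(OCc2ccccc2)cc1O | intermediate
4 | (E)-1-[4-(benzyloxy)-5-chloro-2-hydroxyphenyl]-3-(dimethylamino)prop-2-en-1-one | CN(C)/C=C/C(=O)c1cc(Cl)c(OCc2ccccc2)cc1O | intermediate (not isolated)
5 | 7-(benzyloxy)-6-chloro-4H-chromen-4-one | O=c1ccoc2cc(OCc3ccccc3)c(Cl)cc12 | intermediate
6 | 4-(benzyloxy)phenylboronic acid | OB(O)c1ccc(OCc2ccccc2)cc1 | starting material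
7 | (2R)-7-(benzyloxy)-2-[4-(benzyloxy)phenyl]-6-chlorochroman-4-one | Clc1cc2c(cc1OCc1ccccc1)O[C@@H](c1ccc(OCc3ccccc3)cc1)CC2=O | intermediate
8 | (2R)-7-(benzyloxy)-2-[4-(benzyloxy)phenyl]-6-chloro-4-methoxy-2H-chromene | Clc1cc2c(cc1OCc1ccccc1)O[C@@H](c1ccc(OCc3ccccc3)cc1)C=C2OC | intermediate (not isolated)
9 | methyl (2R,3R)-6-(benzyloxy)-2-[4-(benzyloxy)phenyl]-5-chloro-2,3-dihydrobenzofuran-3-carboxylate | Clc1cc2c(cc1OCc1ccccc1)O[C@@H](c1ccc(OCc3ccccc3)cc1)[C@@H]2C(=O)OC | intermediate
10 | (2R,3R)-6-(benzyloxy)-2-[4-(benzyloxy)phenyl]-5-chloro-2,3-dihydrobenzofuran-3-carboxylic acid | Clc1cc2c(cc1OCc1ccccc1)O[C@@H](c1ccc(OCc3ccccc3)cc1)[C@@H]2C(=O)O | intermediate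
11 | 1,3-bis(benzyloxy)-5-bromobenzene | Brc1cc(OCc2ccccc2)cc(OCc2ccccc2)c1 | starting material
12 | (2R,3R)-6-(benzyloxy)-3-[3,5-bis(benzyloxy)phenyl]-2-[4-(benzyloxy)phenyl]-5-chloro-2,3-dihydrobenzofuran | Clc1cc2c(cc1OCc1ccccc1)O[C@@H](c1ccc(OCc3ccccc3)cc1)[C@@H]2c1cc(OCc2ccccc2)cc(OCc2ccccc2)c1 | intermediate
13 | 2-{(2R,3R)-6-(benzyloxy)-3-[3,5-bis(benzyloxy)phenyl]-2-[4-(benzyloxy)phenyl]-2,3-dihydrobenzofuran-5-yl}-4,4,5,5-tetramethyl-1,3,2-dioxaborolane | CC1(C)OB(OC1(C)C)c1cc2c(cc1OCc1ccccc1)O[C@@H](c1ccc(OCc3ccccc3)cc1)[C@@H]2c1cc(OCc2ccccc2)cc(OCc2ccccc2)c1 | intermediate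
14 | 5,7-dihydroxy-4H-chromen-4-one | O=c1ccoc2cc(O)cc(O)c12 | starting material
15 | 5-hydroxy-7-[(2-methylbut-3-yn-2-yl)oxy]-4H-chromen-4-one | C#CC(C)(C)Oc1cc(O)c2c(c1)occc2=O | intermediate
16 | 5,7-dihydroxy-8-(3-methylbuta-1,2-dien-1-yl)-4H-chromen-4-one | CC(C)=C=Cc1c(O)cc(O)c2c1occc2=O | intermediate (not isolated)
17 | 5-hydroxy-8,8-dimethyl-4H,8H-pyrano[2,3-h]chromen-4-one | CC1(C)C=Cc2c(O1)cc(O)c3c2occc3=O | intermediate
18 | 5-(benzyloxy)-8,8-dimethyl-4H,8H-pyrano[2,3-h]chromen-4-one | CC1(C)C=Cc2c(O1)cc(OCc3ccccc3)c4c2occc4=O | intermediate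
19 | (2S)-5-(benzyloxy)-2-{(2R,3R)-6-(benzyloxy)-3-[3,5-bis(benzyloxy)phenyl]-2-[4-(benzyloxy)phenyl]-2,3-dihydrobenzofuran-5-yl}-8,8-dimethyl-2,3-dihydro-4H,8H-pyrano[2,3-h]chromen-4-one | CC1(C)C=Cc2c(O1)cc(OCc5ccccc5)c6c2O[C@H](c1cc2c(cc1OCc1ccccc1)O[C@@H](c1ccc(OCc3ccccc3)cc1)[C@@H]2c1cc(OCc2ccccc2)cc(OCc2ccccc2)c1)CC6=O | intermediate
20 | (2S)-2-[(2R,3R)-3-(3,5-dihydroxyphenyl)-6-hydroxy-2-(4-hydroxyphenyl)-2,3-dihydrobenzofuran-5-yl]-5-hydroxy-8,8-dimethyl-2,3-dihydro-4H,8H-pyrano[2,3-h]chromen-4-one | CC1(C)C=Cc2c(O1)cc(O)c6c2O[C@H](c1cc2c(cc1O)O[C@@H](c1ccc(O)cc1)[C@@H]2c1cc(O)cc(O)c1)CC6=O | intermediate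
21 | o-quinone allide from ring opening of 20: (2S)-2-[(2R,3R)-3-(3,5-dihydroxyphenyl)-6-hydroxy-2-(4-hydroxyphenyl)-2,3-dihydrobenzofuran-5-yl]-5-hydroxy-8-(3-methylbut-2-en-1-ylidene)-2,3-dihydrochromene-4,7-dione, chain cis to the C7 carbonyl | CC(C)=C/C=C1\C(=O)C=C(O)C2=C1O[C@H](c1cc3c(cc1O)O[C@@H](c1ccc(O)cc1)[C@@H]3c1cc(O)cc(O)c1)CC2=O | intermediate (not isolated)
22 | (2S)-2-[(2R,3R)-3-(3,5-dihydroxyphenyl)-6-hydroxy-2-(4-hydroxyphenyl)-2,3-dihydrobenzofuran-5-yl]-5,7-dihydroxy-8-[(1Z)-3-methylbuta-1,3-dien-1-yl]chroman-4-one (CNP0284772.1) | C=C(C)/C=C\c1c(O)cc(O)c2c1O[C@H](c1cc3c(cc1O)O[C@@H](c1ccc(O)cc1)[C@@H]3c1cc(O)cc(O)c1)CC2=O | target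

## Step count and least certain steps

Total: 14 steps. Longest linear sequence: 11 steps (steps 1–8, then 12–14); the pyranochromone branch is steps 9–11.

**Step 5 (key step).** What may go wrong: migration of the C2 aryl group from C2 to C3 in the diaxial conformer (leading to an isoflavone skeleton), dehydrogenation to the flavone or α-methoxylation in place of rearrangement, and acid-promoted opening of the pyranone through the para-alkoxybenzylic position, which would erode the configuration at C2. Fallback, from 7 back to 9 by a Wolff ring contraction, which forms the same bond without acid and in which only the acyl-bound ring carbon can migrate. The enolate of 7 (LiN(SiMe3)2, THF, −78 °C) would be trapped with 2,2,2-trifluoroethyl trifluoroacetate to give the 3-trifluoroacetyl ketone F1. Diazo transfer with MsN3 and Et3N, with loss of the trifluoroacetyl group, would give the 3-diazo ketone F2. Irradiation in methanol would expel nitrogen and give ketene F3, which adds methanol to give 9 together with its cis epimer F4; DBU would equilibrate F4 to 9.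

**Step 7.** What may go wrong: slow capture of the benzylic radical by nickel, so that dimerisation or reduction of the radical takes over; incomplete anti selectivity at C3; and slow nickel insertion into the C–Cl bond on long irradiation. Fallback, from 10 to 12 without light and with a nucleophilic aryl partner: acid 10 would be converted with N-hydroxytetrachlorophthalimide and diisopropylcarbodiimide into the redox-active ester F5. F5 would be coupled with commercial 3,5-bis(benzyloxy)phenylboronic acid under NiCl2·6H2O, bathophenanthroline and Et3N in dioxane/DMF at 75 °C (decarboxylative Suzuki coupling) to give 12.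

**Step 12.** What may go wrong: slow transmetalation and protodeboronation of the hindered, electron-rich ortho-alkoxy arylboronate, low reactivity of the electron-rich chromone, hydroxide attack at C2 of the chromone, and incomplete catalyst control. Fallback, from 12 and 18 to 19 through a chalcone. Chloride 12 would be vinylated with CH2=CHBF3K (Pd(OAc)2, RuPhos, K3PO4) to styrene F6 and cleaved with OsO4/NaIO4 to aldehyde F7. Chromone 18 would be opened with aqueous NaOH in ethanol, with loss of formate, to acetophenone F8. Claisen–Schmidt condensation of F7 and F8 (KOH, EtOH/THF) would give chalcone F9. Oxa-Michael closure (NaOAc, EtOH, reflux) would give 19 and its C2 epimer F10, which are diastereomers and separable; F10 would be recycled by base equilibration through F9.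

**Step 14.** What may go wrong: thermal re-closure of the quinone allide dominating over the hydrogen shift, trapping of the allide by phenols, secondary photoreactions of the product (geometric isomerisation of the diene), and photochemical opening of the flavanone with epimerisation at C2. Fallback, from 13 and 14 to 22 by cross-coupling. Chromone 14 would be benzylated twice (BnBr, K2CO3, DMF) to 5,7-bis(benzyloxy)chromone F11 and iodinated with N-iodosuccinimide, expected at C8 as the less hindered activated position, to iodochromone F12. Addition of 13 to F12 under the conditions of step 12 would give iodoflavanone F13, and BCl3/C6HMe5 would give iodo hexaphenol F14. Suzuki coupling of F14 with the Z-dienylboronate F15 (Pd(OAc)2, SPhos, K3PO4, aqueous THF, 25 °C) would give 22. F15 would be made from 2-methylbut-1-en-3-yne and pinacolborane by rhodium-catalysed trans-hydroboration ([RhCl(cod)]2, P(i-Pr)3, Et3N).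

## Further compounds

F1 | step 5 | (2R)-7-(benzyloxy)-2-[4-(benzyloxy)phenyl]-6-chloro-3-(trifluoroacetyl)chroman-4-one (C3 unassigned) | Clc1cc2c(cc1OCc1ccccc1)O[C@@H](c1ccc(OCc3ccccc3)cc1)C(C(=O)C(F)(F)F)C2=O
F2 | step 5 | (2S)-7-(benzyloxy)-2-[4-(benzyloxy)phenyl]-6-chloro-3-diazochroman-4-one (same spatial arrangement as 7; descriptor changes by priority) | Clc1cc2c(cc1OCc1ccccc1)O[C@@H](c1ccc(OCc3ccccc3)cc1)C(=[N+]=[N-])C2=O
F3 | step 5 | (2S)-6-(benzyloxy)-2-[4-(benzyloxy)phenyl]-5-chloro-3-(oxomethylidene)-2,3-dihydrobenzofuran (ketene; same spatial arrangement as 7) | Clc1cc2c(cc1OCc1ccccc1)O[C@@H](c1ccc(OCc3ccccc3)cc1)C2=C=O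
F4 | step 5 | methyl (2R,3S)-6-(benzyloxy)-2-[4-(benzyloxy)phenyl]-5-chloro-2,3-dihydrobenzofuran-3-carboxylate (cis) | Clc1cc2c(cc1OCc1ccccc1)O[C@@H](c1ccc(OCc3ccccc3)cc1)[C@H]2C(=O)OC
F5 | step 7 | 4,5,6,7-tetrachloro-1,3-dioxoisoindolin-2-yl (2R,3R)-6-(benzyloxy)-2-[4-(benzyloxy)phenyl]-5-chloro-2,3-dihydrobenzofuran-3-carboxylate | Clc1cc2c(cc1OCc1ccccc1)O[C@@H](c1ccc(OCc3ccccc3)cc1)[C@@H]2C(=O)ON1C(=O)c2c(Cl)c(Cl)c(Cl)c(Cl)c2C1=O
F6 | step 12 | (2R,3R)-6-(benzyloxy)-3-[3,5-bis(benzyloxy)phenyl]-2-[4-(benzyloxy)phenyl]-5-vinyl-2,3-dihydrobenzofuran | C=Cc1cc2c(cc1OCc1ccccc1)O[C@@H](c1ccc(OCc3ccccc3)cc1)[C@@H]2c1cc(OCc2ccccc2)cc(OCc2ccccc2)c1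
F7 | step 12 | (2R,3R)-6-(benzyloxy)-3-[3,5-bis(benzyloxy)phenyl]-2-[4-(benzyloxy)phenyl]-2,3-dihydrobenzofuran-5-carbaldehyde | O=Cc1cc2c(cc1OCc1ccccc1)O[C@@H](c1ccc(OCc3ccccc3)cc1)[C@@H]2c1cc(OCc2ccccc2)cc(OCc2ccccc2)c1
F8 | step 12 | 1-[7-(benzyloxy)-5-hydroxy-2,2-dimethyl-2H-chromen-6-yl]ethanone | CC(=O)c1c(O)c2C=CC(C)(C)Oc2cc1OCc1ccccc1
F9 | step 12 | (E)-1-[7-(benzyloxy)-5-hydroxy-2,2-dimethyl-2H-chromen-6-yl]-3-{(2R,3R)-6-(benzyloxy)-3-[3,5-bis(benzyloxy)phenyl]-2-[4-(benzyloxy)phenyl]-2,3-dihydrobenzofuran-5-yl}prop-2-en-1-one | O=C(/C=C/c1cc2c(cc1OCc1ccccc1)O[C@@H](c1ccc(OCc3ccccc3)cc1)[C@@H]2c1cc(OCc2ccccc2)cc(OCc2ccccc2)c1)c1c(O)c2C=CC(C)(C)Oc2cc1OCc1ccccc1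
F10 | step 12 | (2R)-epimer of 19 at the chromanone C2 | CC1(C)C=Cc2c(O1)cc(OCc5ccccc5)c6c2O[C@@H](c1cc2c(cc1OCc1ccccc1)O[C@@H](c1ccc(OCc3ccccc3)cc1)[C@@H]2c1cc(OCc2ccccc2)cc(OCc2ccccc2)c1)CC6=O
F11 | step 14 | 5,7-bis(benzyloxy)-4H-chromen-4-one | O=c1ccoc2cc(OCc3ccccc3)cc(OCc3ccccc3)c12
F12 | step 14 | 5,7-bis(benzyloxy)-8-iodo-4H-chromen-4-one | O=c1ccoc2c(I)c(OCc3ccccc3)cc(OCc3ccccc3)c12
F13 | step 14 | (2S)-5,7-bis(benzyloxy)-2-{(2R,3R)-6-(benzyloxy)-3-[3,5-bis(benzyloxy)phenyl]-2-[4-(benzyloxy)phenyl]-2,3-dihydrobenzofuran-5-yl}-8-iodochroman-4-one | Ic1c(OCc2ccccc2)cc(OCc2ccccc2)c2c1O[C@H](c1cc3c(cc1OCc1ccccc1)O[C@@H](c1ccc(OCc4ccccc4)cc1)[C@@H]3c1cc(OCc3ccccc3)cc(OCc3ccccc3)c1)CC2=O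
F14 | step 14 | (2S)-2-[(2R,3R)-3-(3,5-dihydroxyphenyl)-6-hydroxy-2-(4-hydroxyphenyl)-2,3-dihydrobenzofuran-5-yl]-5,7-dihydroxy-8-iodochroman-4-one | Ic1c(O)cc(O)c2c1O[C@H](c1cc3c(cc1O)O[C@@H](c1ccc(O)cc1)[C@@H]3c1cc(O)cc(O)c1)CC2=O
F15 | step 14 | 4,4,5,5-tetramethyl-2-[(1Z)-3-methylbuta-1,3-dien-1-yl]-1,3,2-dioxaborolane | C=C(C)/C=C\B1OC(C)(C)C(C)(C)O1
A1 | alternative 1 | methyl (E)-9-{(2R,3R)-3-[3,5-bis(methoxymethoxy)phenyl]-6-(methoxymethoxy)-2-[4-(methoxymethoxy)phenyl]-2,3-dihydrobenzofuran-5-yl}-3,5,7-trioxonon-8-enoate | COC(=O)CC(=O)CC(=O)CC(=O)/C=C/c1cc2c(cc1OCOC)O[C@@H](c1ccc(OCOC)cc1)[C@@H]2c1cc(OCOC)cc(OCOC)c1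
A2 | alternative 1 | (E)-3-{(2R,3R)-3-[3,5-bis(methoxymethoxy)phenyl]-6-(methoxymethoxy)-2-[4-(methoxymethoxy)phenyl]-2,3-dihydrobenzofuran-5-yl}-1-(2,4,6-trihydroxyphenyl)prop-2-en-1-one | O=C(/C=C/c1cc2c(cc1OCOC)O[C@@H](c1ccc(OCOC)cc1)[C@@H]2c1cc(OCOC)cc(OCOC)c1)c1c(O)cc(O)cc1O
A3 | alternative 2 | {5-bromo-4-(methoxymethoxy)-2-[4-(methoxymethoxy)benzyloxy]phenyl}[3,5-bis(methoxymethoxy)phenyl]diazomethane | [N-]=[N+]=C(c1cc(OCOC)cc(OCOC)c1)c1cc(Br)c(OCOC)cc1OCc1ccc(OCOC)cc1
A4 | alternative 2 | (2S,3R)-3-[3,5-bis(methoxymethoxy)phenyl]-5-bromo-6-(methoxymethoxy)-2-[4-(methoxymethoxy)phenyl]-2,3-dihydrobenzofuran (cis) | Brc1cc2c(cc1OCOC)O[C@H](c1ccc(OCOC)cc1)[C@@H]2c1cc(OCOC)cc(OCOC)c1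
A5 | alternative 3 | (3R)-3-[3,5-bis(methoxymethoxy)phenyl]-3-[2-hydroxy-5-(methoxycarbonyl)-4-(methoxymethoxy)phenyl]-2-[4-(methoxymethoxy)phenyl]propanoic acid (C2 unassigned) | OC(=O)C(c1ccc(OCOC)cc1)[C@@H](c1cc(C(=O)OC)c(OCOC)cc1O)c1cc(OCOC)cc(OCOC)c1
A6 | alternative 3 | methyl (2R,3R)-3-[3,5-bis(methoxymethoxy)phenyl]-6-(methoxymethoxy)-2-[4-(methoxymethoxy)phenyl]-2,3-dihydrobenzofuran-5-carboxylate | COC(=O)c1cc2c(cc1OCOC)O[C@@H](c1ccc(OCOC)cc1)[C@@H]2c1cc(OCOC)cc(OCOC)c1
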